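Time is the setting you would turn first, yet on this flask L goes over to Q with a half-life, forward rate alone, far shorter than 8.0 min.

    Q ⇌ E (K1 = 1.5, k1 = 0.080 min⁻¹)
    E ⇌ X (K2 = 0.93, k2 = 0.45 min⁻¹)
    X ⇌ L (K3 = 0.42, k3 = 0.024 min⁻¹)
    L ⇌ Q (k4 = 4.3 min⁻¹)
    Q ⇌ G (K5 = 10, k5 = 0.13 min⁻¹)

| flask | Q | remark | time |
|---|---|---|---|
| Monday's | 0.020 M | a single well-mixed tank run continuously and read at steady state, 40.0 min in it on average |  |
| Saturday's | 0.020 M | everything together in a closed stirred flask, run for 8.0 min | 8.0 min |
| Friday's | 0.020 M | one stirred flow tank at steady state, fed with the mixture as stated, mean residence time 8.0 min |  |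

- order of the set-ups by the share of E in all that became E or X or L, at the outlet or at the end, highest first (Monday's / Saturday's / Friday's)
- share of E in all that became E or X or L, at the outlet or at the end, Monday's
- share of E in all that became E or X or L, at the outlet or at the end, Saturday's
- share of E in all that became E or X or L, at the outlet or at the end, Friday's

- the stated concentrations are those of everything mixed, before any reaction; amounts are the same in each set-up
- run time (Saturday's): 8.0 min

The step from L to Q has as its equilibrium constant the inverse of the product of the constants of the steps from Q through E and X to L, so that product is the tie ratio, c_L over c_Q once the step between L and Q has balanced: 0.586. That balance is a fast pre-equilibrium. Q goes to L at 2.52 min⁻¹, much faster than the 0.080 min⁻¹ at which it goes to E, and the balance comes within about 0.147 min, much shorter than 8.0 min.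

Turn the time first. By their forward rates alone, Q has half-lives of 8.7 min towards E and 5.3 min towards G, and L stands tied to whatever Q remains. At 40.0 min, longer than either, Q is drawn further down and L follows. L then counts for less in the sum beside E and X, so by hand the share of E rises with time.

Turn the vessel next, at equal time. Treat Q and L as one pool, draining to E and G at 0.132 min⁻¹ if you count no way back. Over 8.0 min, Saturday's closed flask keeps 34.7% of the pool, while Friday's tank, with that time as its mean residence time and its contents at outlet strength, keeps 48.6%, which is more. By the tie, that puts L near 12.8% of the charge on Saturday's and 18.0% on Friday's. My order is therefore Monday's, Saturday's, Friday's.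

The forecast gives the opposite order, Friday's > Saturday's > Monday's, with 54.1% for Monday's, 55.3% for Saturday's and 58.3% for Friday's, taking the step from L to Q “with no reverse term despite the quoted equilibrium constant”.

The flask gives Monday's > Saturday's > Friday's: 39.3% on Monday's, 36.4% on Saturday's, 29.6% on Friday's. With the way from Q to L struck out, Friday's minus Monday's becomes 4.2 percentage points. On Friday's outlet, Q stands at 31.4% of the charge, so the tie ratio of 0.586 puts L near 18.4%, and with E at 11.6% and X at 9.81% that reckons the share of E at about 29.1%.

The constants used here stand for no real mixture; the run is a simulation.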